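## Retrosynthetic overview
- Last operations: asymmetric transfer hydrogenation of the C7′ ketone, then removal of the acetate and the two aryl TIPS groups.
- The only ring, the THF, is closed by a 5-exo atom-transfer radical cyclisation (ATRC) that forms the C8–C8′ bond. The α-keto radical comes from an α-bromo aryl ketone and adds to an allyl ether whose carbinol carbon (C7) is already set.
- The cyclisation precursor is made by coupling the (S)-allylic alcohol (CBS reduction of an aryl vinyl ketone) with the α-bromo vinyl ketone generated in situ from the α,β-dibromo ketone.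
- Both aryl fragments come from one Friedel–Crafts acylation of guaiacol (made from catechol) with 3-chloropropionyl chloride.

Assumptions: acylation of guaiacol goes para to the phenol OH. C8′ (α to the aroyl group) can be equilibrated with mild base.

## Route

**Step 1**
Reactants: 1 catechol
Product: 2 guaiacol (2-methoxyphenol)
Conditions: dimethyl carbonate (solvent), K2CO3 (cat.), 160–180 °C, sealed tube
Reagents that add atoms: dimethyl carbonate, COC(=O)OC (supplies the OCH3 carbon)
Why: base-catalysed O-methylation with dimethyl carbonate is strongly mono-selective for catechol; no stereocentre is formed.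

**Step 2**
Reactants: 2 guaiacol; 3 3-chloropropionyl chloride
Product: 4 3-chloro-1-(4-hydroxy-3-methoxyphenyl)propan-1-one
Conditions: AlCl3 (2.5 equiv), ClCH2CH2Cl, 0 → 50 °C
Reagents that add atoms: none
Why: Friedel–Crafts acylation (direct, or by O-acylation then Fries rearrangement) goes para to the strongest donor, the O–AlCl2 group; no stereocentre is formed.

**Step 3**
Reactants: 4
Product: 5 1-[3-methoxy-4-(triisopropylsilyloxy)phenyl]prop-2-en-1-one (aryl vinyl ketone)
Conditions: TIPSCl, imidazole, DMF, 0 °C; then Et3N (3 equiv), rt (one pot)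
Reagents that add atoms: TIPSCl, CC(C)[Si](Cl)(C(C)C)C(C)C
Why: silylation protects the phenol, then E1cB dehydrochlorination of the β-chloro ketone gives the vinyl ketone; no stereocentre is formed.

**Step 4**
Reactants: 5
Product: 6 (S)-1-[3-methoxy-4-(TIPSO)phenyl]prop-2-en-1-ol
Conditions: (R)-Me-CBS (10 mol %), catecholborane (1.5 equiv), toluene, –78 °C
Reagents that add atoms: none (hydride only; the boron is removed on work-up)
Why: Corey–Bakshi–Shibata 1,2-reduction of the enone (catecholborane avoids hydroboration of the vinyl group) sets the carbinol centre as (S). This becomes C7 of the target, and the aryl group is treated as the larger ketone substituent.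

**Step 5**
Reactants: 5 (a second portion)
Product: 7 2,3-dibromo-1-[3-methoxy-4-(TIPSO)phenyl]propan-1-one
Conditions: Br2 (1.05 equiv), CH2Cl2, 0 °C, dark
Reagents that add atoms: bromine, BrBr
Why: electrophilic anti-addition of Br2 to the vinyl group; the bulky TIPS ether shields the ring position ortho to oxygen, and the acyl group deactivates the ring. The new C2 stereocentre is racemic and irrelevant, because C8′ becomes a radical later.

**Step 6**
Reactants: 7 dibromo ketone (1.3 equiv); 6 (S)-allylic alcohol (1.0 equiv)
Product: 8 (S)-2-bromo-3-{[1-(3-methoxy-4-TIPSO-phenyl)allyl]oxy}-1-[3-methoxy-4-(TIPSO)phenyl]propan-1-one (C7 = S, C8′ epimeric mixture)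
Conditions: Et3N (2 equiv), CH2Cl2, 0 °C → rt
Reagents that add atoms: none (Et3N is removed as its HBr salt)
Why: Proposed new method: Et3N dehydrobrominates 7 (E1cB) to the highly electrophilic 2-bromo-1-arylprop-2-en-1-one, and amine-assisted oxa-Michael addition of 6 gives the α-bromo-β-alkoxy ketone; the closest known reactions are amine-promoted alcohol additions to α-haloenones and dibromoketone/alkoxide couplings. The C–O bond at the carbinol carbon is untouched, so C7 keeps its configuration. Brominating before the alkene-bearing ether is introduced avoids bromination of the vinyl group.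

**Step 7 (key radical step)**
Reactants: 8
Product: 9 2-aryl-3-(bromomethyl)-4-aroyltetrahydrofuran (2,3-trans; C4 (C8′) as a cis/trans mixture; both aryl groups 3-methoxy-4-TIPSO-phenyl)
Conditions: CuBr (20 mol %), Me6TREN (20 mol %), Cu(0) wire, toluene (0.02 M), 60 °C
Reagents that add atoms: none (the bromine is transferred within the substrate)
Why: atom-transfer radical cyclisation (5-exo-trig): Cu(I) abstracts Br to give the α-keto radical, which adds to the terminal alkene, and the primary radical takes Br back from Cu(II). The pseudo-equatorial C7 aryl group in the chair-like transition state places the new CH2Br trans to it (Beckwith–Houk), and C8′ is set only kinetically.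

**Step 8**
Reactants: 9
Product: 10 all-trans 4-aroyl-2-aryl-THF-3-ylmethyl acetate (2,3-trans, 3,4-trans)
Conditions: CsOAc (3 equiv), DMF, 90 °C; then DBU (0.2 equiv), rt
Reagents that add atoms: cesium acetate, CC(=O)[O-].[Cs+]
Why: SN2 displacement of the primary bromide by acetate (a weak base, which limits γ-halo-ketone cyclopropanation). DBU is added only after the bromide is consumed and equilibrates C8′, the only acidic stereocentre, to the thermodynamic 3,4-trans isomer; any retro-oxa-Michael ring opening re-closes at the achiral C9′ and leaves C7 untouched.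

**Step 9**
Reactants: 10
Product: 11 (7′S)-secondary benzylic alcohol, C9 acetate, both aryl–OTIPS
Conditions: RuCl[(S,S)-TsDPEN](p-cymene) (2 mol %), HCOOH/Et3N (5:2), CH2Cl2, 30 °C
Reagents that add atoms: none
Why: Noyori asymmetric transfer hydrogenation is catalyst-controlled and sets C7′ as (S) (aryl > ring carbon, as in acetophenone → (S)-alcohol with the (S,S) catalyst). The acidic, buffered conditions do not epimerise C8′, and the acetate survives.

**Step 10**
Reactants: 11
Product: 12 target, {(2S,3R,4S)-4-[(S)-hydroxy(4-hydroxy-3-methoxyphenyl)methyl]-2-(4-hydroxy-3-methoxyphenyl)oxolan-3-yl}methanol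
Conditions: TBAF (4 equiv), THF, 0 °C → rt; then K2CO3, MeOH, rt
Reagents that add atoms: none
Why: fluoride removes the aryl TIPS ethers and methanolysis removes the acetate; all four stereocentres are already set and none is touched.

## Compound list
1 | catechol | Oc1ccccc1O | starting material
2 | guaiacol | COc1ccccc1O | intermediate
3 | 3-chloropropionyl chloride | ClCCC(=O)Cl | starting material
4 | 3-chloro-1-(4-hydroxy-3-methoxyphenyl)propan-1-one | COc1cc(C(=O)CCCl)ccc1O | intermediate
5 | 1-[3-methoxy-4-(TIPSO)phenyl]prop-2-en-1-one | C=CC(=O)c1ccc(O[Si](C(C)C)(C(C)C)C(C)C)c(OC)c1 | intermediate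
6 | (S)-1-[3-methoxy-4-(TIPSO)phenyl]prop-2-en-1-ol | C=C[C@H](O)c1ccc(O[Si](C(C)C)(C(C)C)C(C)C)c(OC)c1 | intermediate
7 | 2,3-dibromo-1-[3-methoxy-4-(TIPSO)phenyl]propan-1-one (racemic at C2) | COc1cc(C(=O)C(Br)CBr)ccc1O[Si](C(C)C)(C(C)C)C(C)C | intermediate
8 | α-bromo-β-(allyloxy) ketone (C7 = S, C8′ epimeric mixture; both aryl = 3-methoxy-4-TIPSO-phenyl) | C=C[C@H](OCC(Br)C(=O)c1ccc(O[Si](C(C)C)(C(C)C)C(C)C)c(OC)c1)c1ccc(O[Si](C(C)C)(C(C)C)C(C)C)c(OC)c1 | intermediate
9 | 3-(bromomethyl)-2-aryl-4-aroyl-THF, 2,3-trans (C4 unspecified) | COc1cc(C(=O)C2CO[C@H](c3ccc(O[Si](C(C)C)(C(C)C)C(C)C)c(OC)c3)[C@H]2CBr)ccc1O[Si](C(C)C)(C(C)C)C(C)C | intermediate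
10 | all-trans 4-aroyl-2-aryl-THF-3-ylmethyl acetate | COc1cc(C(=O)[C@@H]2CO[C@H](c3ccc(O[Si](C(C)C)(C(C)C)C(C)C)c(OC)c3)[C@H]2COC(C)=O)ccc1O[Si](C(C)C)(C(C)C)C(C)C | intermediate
11 | 7′S alcohol from 10 | COc1cc([C@@H](O)[C@@H]2CO[C@H](c3ccc(O[Si](C(C)C)(C(C)C)C(C)C)c(OC)c3)[C@H]2COC(C)=O)ccc1O[Si](C(C)C)(C(C)C)C(C)C | intermediate
12 | {(2S,3R,4S)-4-[(S)-hydroxy(4-hydroxy-3-methoxyphenyl)methyl]-2-(4-hydroxy-3-methoxyphenyl)oxolan-3-yl}methanol | COc1cc([C@@H](O)[C@@H]2CO[C@H](c3ccc(O)c(OC)c3)[C@H]2CO)ccc1O | target

## Totals
Total steps: 10. Longest linear sequence: 9 (steps 1, 2, 3, 4, 6, 7, 8, 9, 10; catechol → 2 → 4 → 5 → 6 → 8 → 9 → 10 → 11 → 12). Step 5 is a parallel branch from 5.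

## Three steps most likely to fail
1. **Step 7 (radical cyclisation).** The yield or the 2,3-trans selectivity may be poor, the allylic-benzylic C7–H may be abstracted, or the amine ligand may eliminate the β-alkoxy-α-bromo ketone.
   Fallback: a Pd(0)-catalysed 5-exo alkylative (Heck-type) cyclisation of 8 to the exocyclic 3-methylene THF, then hydroboration/oxidation (9-BBN; NaBO3) to the CH2OH. This replaces steps 7–8 with an organometallic ring closure, and the C8 centre is re-set by face-selective hydroboration.
2. **Step 6 (dehydrobromination/oxa-Michael coupling).** The hindered secondary alcohol may add poorly to the bromo-enone, or the adduct may undergo retro-Michael elimination.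
   Fallback: reverse the order. Add 6 to vinyl ketone 5 by PBu3-catalysed oxa-Michael addition, then brominate α via the silyl enol ether (TMSOTf, Et3N; then NBS, –78 °C), which is far more nucleophilic than the allyl alkene.
3. **Step 4 (CBS reduction).** Aryl and vinyl are similar in size, so the enantioselectivity for the (S)-alcohol may be modest.
   Fallback: reduce 5 to the racemic allylic alcohol (NaBH4, CeCl3), then resolve it by lipase-catalysed acylation (CAL-B, vinyl acetate) and carry the unacylated (S)-alcohol forward.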